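**Plan**
1. The target is a single benzene ring with OAc at C1, OMe at C2, OH at C4 and n-pentadecyl at C6. An acetate at C1 flanked by the C2 methoxy and the C6 chain, with the C4 oxygen para, is the Baeyer–Villiger image of a 2-alkoxy-4-oxy-6-alkylacetophenone, which is the pattern formed when a 1-alkoxy-3-silyloxycyclohexa-1,3-diene is benzannulated with a 4-alkylbut-3-yn-2-one.
2. Retrosynthesis: cut O4–Si (protecting group), then turn C1–O back into C1–acetyl (retro-Baeyer–Villiger). Then cut ring bonds C1–C2 and C5–C6 while restoring a two-carbon bridge between C2 and C5 (retro-Alder–Rickert), which gives a silyloxy diene and nonadec-3-yn-2-one. The ynone is cut at its C(O)–C(sp) bond.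
3. Forward: the diene comes in one step from 3-methoxycyclohex-2-enone, and the C15 chain enters ready-made in the ynone (1-heptadecyne plus an acetyl donor). The only ring, the arene, arises in step 3 by [4+2] cycloaddition and loss of ethylene. Peracid oxidation and desilylation finish the synthesis.
4. Stereochemistry: the target has no stereocentre and no stereogenic double bond. The only selectivity to control is the regiochemistry of the cycloaddition, which sets the 1,2,4,6 pattern.

Key step: step 3

Assumption: 1-heptadecyne is taken as a purchasable alkyne; ring positions are cited in target numbering (C1 = acetoxy-bearing carbon).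

Step 1
Reactants: 1 3-methoxycyclohex-2-en-1-one
Product: 3 1-methoxy-3-(tert-butyldimethylsilyloxy)cyclohexa-1,3-diene, via lithium dienolate 2 (not isolated)
Conditions: LiN(i-Pr)2 (LDA, commercial solution, 1.1 equiv), THF, −78 °C; TBSCl, DMPU, −78 °C to rt; non-aqueous work-up (pentane, filtration), Kugelrohr distillation
Reagents that add atoms: tert-butyldimethylsilyl chloride (TBSCl), CC(C)(C)[Si](C)(C)Cl
Why: Kinetic alpha'-deprotonation of the vinylogous ester gives the cross-conjugated lithium dienolate, and its O-silylation by TBSCl in the presence of DMPU (silyl enol ether formation) should deliver the 1-methoxy-3-silyloxy diene without creating a stereocentre.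

Step 2
Reactants: 4 1-heptadecyne, 5 N-methoxy-N-methylacetamide
Product: 8 nonadec-3-yn-2-one, via lithium heptadecynide 6 (not isolated), via lithium hemiaminal alkoxide 7 (not isolated)
Conditions: n-BuLi, THF, −78 °C; then 5, −78 to 0 °C; inverse quench into cold 1 M HCl
Reagents that add atoms: none
Why: Weinreb ketone synthesis, in which the lithium acetylide adds once to the N-methoxy-N-methylamide and the lithium chelate holds back the ketone until the cold acidic quench, which also protonates the released N,O-dimethylhydroxylamine so that it cannot add to the ynone.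

Step 3
Reactants: 3 1-methoxy-3-(tert-butyldimethylsilyloxy)cyclohexa-1,3-diene, 8 nonadec-3-yn-2-one
Product: 10 1-[4-(tert-butyldimethylsilyloxy)-2-methoxy-6-pentadecylphenyl]ethanone, via bicyclo[2.2.2]octadiene adduct 9 (not isolated)
Conditions: 3 (2 equiv), neat under Ar, sealed tube, 120 °C then 180 °C
Reagents that add atoms: none
Why: The electron-rich 1-methoxy-3-silyloxy diene and the acetyl-activated alkyne should combine in a thermal, normal-electron-demand Diels–Alder reaction to the bicyclo[2.2.2]octa-2,5-diene 9, which on further heating undergoes [4+2] cycloreversion, losing its saturated C7–C8 bridge as ethylene, with the gain of aromaticity making the loss irreversible. This is the Alder–Rickert reaction, and its closest precedent is the benzannulation of 1-alkoxy-3-silyloxycyclohexa-1,3-dienes with acetylenic ketones and esters to resorcinol derivatives. The benzene ring is closed intermolecularly by the concerted, suprafacial [4π+2π] cycloaddition that forms C5–C6 and C1–C2 in one asynchronous event, so no exo/endo ring-closure rule applies. No stereocentre survives, because the two bridgehead centres of racemic 9 are erased on aromatization. The selectivity needed is regiochemical and is secured by matched polarization: the unsubstituted diene terminus, activated by both the silyl enol ether and the vinylogous methyl enol ether, carries the largest HOMO coefficient and bonds to the chain-bearing beta-carbon of the ynone, so the acetyl carbon joins the methoxy-bearing terminus. Excess diene and staged heating (cycloaddition first, extrusion second) are meant to limit diene isomerization before the cycloaddition.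

Step 4
Reactants: 10 1-[4-(tert-butyldimethylsilyloxy)-2-methoxy-6-pentadecylphenyl]ethanone
Product: 12 4-(tert-butyldimethylsilyloxy)-2-methoxy-6-pentadecylphenyl acetate, via Criegee peroxyhemiketal 11 (not isolated)
Conditions: mCPBA (2 equiv), CF3CO2H (0.1 equiv), CH2Cl2, 0 °C to rt, dark; aq. Na2S2O3/NaHCO3 work-up
Reagents that add atoms: 3-chloroperoxybenzoic acid (mCPBA), OOC(=O)c1cccc(Cl)c1
Why: Baeyer–Villiger oxidation, in which the peracid adds to the ketone and the electron-rich aryl group (ortho-methoxy, para-silyloxy, twisted out of conjugation by its two ortho substituents) migrates to oxygen in preference to methyl, giving the aryl acetate directly while the aryl silyl ether and the alkyl chain stay untouched.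

Step 5
Reactants: 12 4-(tert-butyldimethylsilyloxy)-2-methoxy-6-pentadecylphenyl acetate
Product: 13 4-hydroxy-2-methoxy-6-pentadecylphenyl acetate
Conditions: Bu4NF (TBAF, 1.1 equiv), AcOH (1.1 equiv), THF, 0 °C
Reagents that add atoms: none
Why: Fluoride-mediated desilylation of an aryl silyl ether, with acetic acid buffering so that the phenoxide concentration stays low and the hindered C1 acetate is neither cleaved nor transferred.

**Compound list**
1 | 3-methoxycyclohex-2-en-1-one | COC1=CC(=O)CCC1 | starting material
2 | lithium 5-methoxycyclohexa-1,5-dien-1-olate | COC1=CC([O-])=CCC1.[Li+] | intermediate, not isolated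
3 | 1-methoxy-3-(tert-butyldimethylsilyloxy)cyclohexa-1,3-diene | COC1=CC(O[Si](C)(C)C(C)(C)C)=CCC1 | intermediate
4 | 1-heptadecyne | C#CCCCCCCCCCCCCCCC | starting material
5 | N-methoxy-N-methylacetamide | CON(C)C(C)=O | starting material
6 | lithium heptadec-1-yn-1-ide | [Li+].[C-]#CCCCCCCCCCCCCCCC | intermediate, not isolated
7 | lithium 2-[methoxy(methyl)amino]nonadec-3-yn-2-olate | CCCCCCCCCCCCCCCC#CC(C)([O-])N(C)OC.[Li+] | intermediate, not isolated
8 | nonadec-3-yn-2-one | CCCCCCCCCCCCCCCC#CC(C)=O | intermediate
9 | 1-[5-(tert-butyldimethylsilyloxy)-1-methoxy-3-pentadecylbicyclo[2.2.2]octa-2,5-dien-2-yl]ethanone (racemic) | COC12CCC(C(CCCCCCCCCCCCCCC)=C1C(C)=O)C(O[Si](C)(C)C(C)(C)C)=C2 | intermediate, not isolated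
10 | 1-[4-(tert-butyldimethylsilyloxy)-2-methoxy-6-pentadecylphenyl]ethanone | CCCCCCCCCCCCCCCc1cc(O[Si](C)(C)C(C)(C)C)cc(OC)c1C(C)=O | intermediate
11 | 1-[4-(tert-butyldimethylsilyloxy)-2-methoxy-6-pentadecylphenyl]-1-hydroxyethyl 3-chlorobenzenecarboperoxoate (racemic) | CCCCCCCCCCCCCCCc1cc(O[Si](C)(C)C(C)(C)C)cc(OC)c1C(C)(O)OOC(=O)c1cccc(Cl)c1 | intermediate, not isolated
12 | 4-(tert-butyldimethylsilyloxy)-2-methoxy-6-pentadecylphenyl acetate | CCCCCCCCCCCCCCCc1cc(O[Si](C)(C)C(C)(C)C)cc(OC)c1OC(C)=O | intermediate
13 | 4-hydroxy-2-methoxy-6-pentadecylphenyl acetate | CCCCCCCCCCCCCCCc1cc(O)cc(OC)c1OC(C)=O | target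

**Step count**
Total steps: 5 (steps 1 and 2 run in parallel and converge in step 3).
Longest linear sequence: 4 steps (step 1 or 2, then steps 3, 4 and 5).

**Steps most likely to fail**

Step 3. The 4-alkyl ynone may cycloadd slowly. At the temperature then needed, 1,5-hydrogen shifts in the cyclohexadiene could scramble the diene before it reacts, leading to regioisomeric or methoxy-free arenes. Stepwise Mukaiyama–Michael addition without ring closure, or incomplete ethylene extrusion, are further possibilities. The fallback sets out from 8 and makes the same two ring bonds with an acyclic diene that aromatizes by elimination instead of cycloreversion. The known ketene acetal 4,4-dimethoxybut-3-en-2-one (COC(OC)=CC(C)=O) would be silylated (Me3SiCl, Et3N, ZnCl2 cat.) to 1,1-dimethoxy-3-(trimethylsilyloxy)buta-1,3-diene F1 and heated with 8 (toluene, 110 °C). The primary cycloadduct 1-[6,6-dimethoxy-2-pentadecyl-4-(trimethylsilyloxy)cyclohexa-1,4-dien-1-yl]ethanone F2 should lose methanol in the flask to give 1-[2-methoxy-6-pentadecyl-4-(trimethylsilyloxy)phenyl]ethanone F3. Dilute HCl in THF on work-up would then give 1-(4-hydroxy-2-methoxy-6-pentadecylphenyl)ethanone F4. Silylation of F4 (TBSCl, imidazole, DMF) comes back to the route at 10.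

Step 4. Peracid addition to the doubly ortho-substituted, twisted ketone may be slow. Electrophilic hydroxylation of the electron-rich ring at C3 or C5, or acid-induced loss of the silyl ether, could then compete with aryl migration. The fallback sets out from 4 and carries a formyl group in place of the acetyl group, since aldehydes react with peracids much faster. Formylation of the lithium acetylide of 4 (n-BuLi, THF, −78 °C; DMF; inverse quench into aq. KH2PO4) would give octadec-2-ynal F5. Heating F5 with 3 as in step 3 should pass through the adduct 5-(tert-butyldimethylsilyloxy)-1-methoxy-3-pentadecylbicyclo[2.2.2]octa-2,5-diene-2-carbaldehyde F6 and give 4-(tert-butyldimethylsilyloxy)-2-methoxy-6-pentadecylbenzaldehyde F7 after ethylene loss. Dakin-type Baeyer–Villiger oxidation (mCPBA, NaHCO3, CH2Cl2, 0 °C) would give 4-(tert-butyldimethylsilyloxy)-2-methoxy-6-pentadecylphenyl formate F8. Mild methanolysis (Et3N, MeOH, 0 °C) would free 4-(tert-butyldimethylsilyloxy)-2-methoxy-6-pentadecylphenol F9. Acetylation (Ac2O, pyridine, DMAP) comes back to the route at 12.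

Step 5. The phenoxide formed on desilylation may attack the aryl acetate of another molecule, or the acetate may be lost. Either would give mixtures of diol, regioisomeric monoacetate and diacetate. The fallback sets out from 12 and accepts the loss of differentiation. Desilylation followed by acetylation in the same flask (Bu4NF, THF; then Ac2O, pyridine, DMAP) would converge all material on 2-methoxy-6-pentadecyl-1,4-phenylene diacetate F10. Selective aminolysis of the unhindered C4 acetate (pyrrolidine, 1 equiv, CH2Cl2, 0 °C) should then leave the C1 acetate, which is shielded by the methoxy group and the pentadecyl chain. This comes back to the route at 13.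

**Further compounds**
F1 | step 3 | 1,1-dimethoxy-3-(trimethylsilyloxy)buta-1,3-diene | COC(OC)=CC(=C)O[Si](C)(C)C
F2 | step 3 | 1-[6,6-dimethoxy-2-pentadecyl-4-(trimethylsilyloxy)cyclohexa-1,4-dien-1-yl]ethanone | CCCCCCCCCCCCCCCC1=C(C(C)=O)C(OC)(OC)C=C(O[Si](C)(C)C)C1
F3 | step 3 | 1-[2-methoxy-6-pentadecyl-4-(trimethylsilyloxy)phenyl]ethanone | CCCCCCCCCCCCCCCc1cc(O[Si](C)(C)C)cc(OC)c1C(C)=O
F4 | step 3 | 1-(4-hydroxy-2-methoxy-6-pentadecylphenyl)ethanone | CCCCCCCCCCCCCCCc1cc(O)cc(OC)c1C(C)=O
F5 | step 4 | octadec-2-ynal | CCCCCCCCCCCCCCCC#CC=O
F6 | step 4 | 5-(tert-butyldimethylsilyloxy)-1-methoxy-3-pentadecylbicyclo[2.2.2]octa-2,5-diene-2-carbaldehyde (racemic) | COC12CCC(C(CCCCCCCCCCCCCCC)=C1C=O)C(O[Si](C)(C)C(C)(C)C)=C2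
F7 | step 4 | 4-(tert-butyldimethylsilyloxy)-2-methoxy-6-pentadecylbenzaldehyde | CCCCCCCCCCCCCCCc1cc(O[Si](C)(C)C(C)(C)C)cc(OC)c1C=O
F8 | step 4 | 4-(tert-butyldimethylsilyloxy)-2-methoxy-6-pentadecylphenyl formate | CCCCCCCCCCCCCCCc1cc(O[Si](C)(C)C(C)(C)C)cc(OC)c1OC=O
F9 | step 4 | 4-(tert-butyldimethylsilyloxy)-2-methoxy-6-pentadecylphenol | CCCCCCCCCCCCCCCc1cc(O[Si](C)(C)C(C)(C)C)cc(OC)c1O
F10 | step 5 | 2-methoxy-6-pentadecyl-1,4-phenylene diacetate | CCCCCCCCCCCCCCCc1cc(OC(C)=O)cc(OC)c1OC(C)=O
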